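The quinone ring, read in its triketo tautomer, is an oxalyl unit (C1=O, C2–OH) joined to a four-carbon chain. That chain is C3, the α-carbon of the C4 ketone, plus the methyl enol ether C5(OMe)=C6H. The route rests on a formal [4+2] bis-acylation of the acyclic α-methoxy enone CH2=C(OMe)–CO–CH2CH2–CH(OAc)–C13H27 with oxalyl chloride. C6 is acylated first. Soft enolisation then lets C3 attack the remaining acid chloride carbon C2. This closes the six-membered ring directly at the hydroxyquinone oxidation level, with OMe, OH and the (R)-acetate already in place and no redox or protecting-group step. The stereocentre comes from a glutamic-acid-derived lactone.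

Key step: step 4

Ring numbering used below: C1 = C=O next to C–OH, C2 = C–OH, C3 = carbon bearing the side chain, C4 = second C=O, C5 = C–OMe, C6 = C–H.
Assumption: compounds 1, 2, 5 and 9 are taken as commercial. The C5=C6 geometry of 10 is left undefined because it should equilibrate under the reaction conditions.

Step 1
Reactants: 1 (S)-(5-oxotetrahydrofuran-2-yl)methyl 4-methylbenzenesulfonate; 2 dodecylmagnesium bromide
Product: 4 (R)-5-tridecyldihydrofuran-2(3H)-one, via didodecylcuprate 3 (not isolated)
Conditions: 2 (3 equiv), CuBr·SMe2 (1.5 equiv), THF, −40 °C; then 1, −40 → −10 °C; aq NH4Cl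
Reagents that add atoms: none
Why: SN2 displacement of a primary tosylate by a diorganocuprate, soft enough to spare the lactone carbonyl at low temperature; the stereocentre is not touched and its descriptor changes from S to R only because the CIP ranking of the two carbon substituents is reversed.

Step 2
Reactants: 4 (R)-5-tridecyldihydrofuran-2(3H)-one; 5 methyl vinyl ether
Product: 7 (R)-6-hydroxy-2-methoxynonadec-1-en-3-one, via 1-methoxyvinyllithium 6 (not isolated)
Conditions: 5 (excess), t-BuLi, THF, −78 → 0 °C; then 4, −78 °C; H2O quench at −78 °C; Et3N-deactivated silica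
Reagents that add atoms: none
Why: α-Lithiation of the vinyl ether gives an acyl-anion equivalent that should add only once to the lactone, because the lithium hemiketal alkoxide persists at −78 °C until the quench (organolithium monoaddition to a lactone); the carbinol centre is a spectator.

Step 3
Reactants: 7 (R)-6-hydroxy-2-methoxynonadec-1-en-3-one
Product: 8 (R)-2-methoxy-3-oxononadec-1-en-6-yl acetate
Conditions: Ac2O, Et3N, DMAP (cat.), CH2Cl2, 0 °C → rt
Reagents that add atoms: acetic anhydride CC(=O)OC(C)=O
Why: DMAP-catalysed O-acylation of the secondary alcohol in the open hydroxy-ketone form, which conjugation of the ketone with the enol ether favours over the lactol; the C–O bond is not broken, so the configuration is retained.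

Step 4
Reactants: 8 (R)-2-methoxy-3-oxononadec-1-en-6-yl acetate; 9 oxalyl chloride
Product: 12 (R)-1-(2-hydroxy-5-methoxy-3,6-dioxocyclohexa-1,4-dien-1-yl)pentadecan-2-yl acetate, via acid chloride 10 (not isolated), via ene-trione tautomer 11 (not isolated)
Conditions: 9 (3 equiv), CH2Cl2, 0 °C → rt, then evaporate; MgBr2·OEt2, i-Pr2NEt, CH2Cl2 (high dilution), −20 °C → rt; 1 M HCl work-up
Reagents that add atoms: none
Why: Proposed new method: oxalyl chloride should first C-acylate the enol-ether terminus C6 of 8 (addition to an α-chloro ether, then loss of HCl), the only π-nucleophile present while C3 is still locked in the ketone form, so that acid chloride 10 carries the complete C3–C4–C5–C6–C1–C2 chain. After removal of excess reagent, MgBr2/i-Pr2NEt soft-enolises the C4 ketone, which has α-hydrogens only at C3, and the magnesium enolate attacks the acid chloride carbon C2 in a 6-(enolendo)-exo-trig closure; loss of chloride gives ene-trione 11, whose C3–H enolises toward C2 to the hydroxyquinone, held as its magnesium chelate until acidic work-up. The closest known reaction types are the acylation of alkyl vinyl ethers with oxalyl chloride to 4-alkoxy-2-oxobut-3-enoyl chlorides, the MgBr2-mediated soft-enolisation C-acylation of ketones with acid chlorides, and the Claisen/Dieckmann closures of α-keto esters that give 2,5-dihydroxybenzoquinones; their merger into one annulation on an α-alkoxy enone is the new element. Only the isomer of 10 with the C4 and C1 acyl groups cis on C5=C6 can close, but this push–pull alkene should isomerise readily by reversible halide addition at C5, so both geometries drain into one product. Chemoselectivity rests on C2 being far more electrophilic than the vinylogous-ester ketone C1 (whose five-ring aldol is reversible) and on magnesium chelation favouring C- over O-acylation, with irreversible formation of the strongly acidic quinone enol as the sink. C3 of 11 is only a transient stereocentre erased by enolisation, and the remote (R)-acetate, inert to these non-nucleophilic conditions, is carried through unchanged.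

Compound list
1 | (S)-(5-oxotetrahydrofuran-2-yl)methyl 4-methylbenzenesulfonate | Cc1ccc(cc1)S(=O)(=O)OC[C@@H]2CCC(=O)O2 | starting material
2 | dodecylmagnesium bromide | CCCCCCCCCCCC[Mg]Br | starting material
3 | bromomagnesium didodecylcuprate (not isolated) | CCCCCCCCCCCC[Cu-]CCCCCCCCCCCC.[Mg+]Br | intermediate
4 | (R)-5-tridecyldihydrofuran-2(3H)-one | CCCCCCCCCCCCC[C@@H]1CCC(=O)O1 | intermediate
5 | methyl vinyl ether | C=COC | starting material
6 | 1-methoxyvinyllithium (not isolated) | [Li]C(=C)OC | intermediate
7 | (R)-6-hydroxy-2-methoxynonadec-1-en-3-one | CCCCCCCCCCCCC[C@H](CCC(=O)C(=C)OC)O | intermediate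
8 | (R)-2-methoxy-3-oxononadec-1-en-6-yl acetate | CCCCCCCCCCCCC[C@H](CCC(=O)C(=C)OC)OC(C)=O | intermediate
9 | oxalyl chloride | O=C(Cl)C(=O)Cl | starting material
10 | (R)-8-acetoxy-4-methoxy-2,5-dioxohenicos-3-enoyl chloride, alkene geometry mobile (not isolated) | CCCCCCCCCCCCC[C@H](CCC(=O)C(OC)=CC(=O)C(=O)Cl)OC(C)=O | intermediate
11 | (2R)-1-(4-methoxy-2,5,6-trioxocyclohex-3-en-1-yl)pentadecan-2-yl acetate, ene-trione tautomer (not isolated) | CCCCCCCCCCCCC[C@H](CC1C(=O)C(=O)C=C(OC)C1=O)OC(C)=O | intermediate
12 | (R)-1-(2-hydroxy-5-methoxy-3,6-dioxocyclohexa-1,4-dien-1-yl)pentadecan-2-yl acetate | CCCCCCCCCCCCC[C@H](CC1=C(O)C(=O)C=C(OC)C1=O)OC(C)=O | target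

Total step count: 4. Longest linear sequence: 4.

Steps most likely to fail

Step 4. The captodative enol ether may be too weak a π-nucleophile. Acylation at C6 could then stall, or the ketone enol could be attacked instead. In the second stage, three processes may outrun ring closure: O-acylation of the enolate, loss of CO from the α-keto acid chloride, and intermolecular acylation.
- The fallback uses known chemistry, sets out from 8 and returns at 12.
- Mild hydrolysis of the enol ether (oxalic acid on wet silica, CH2Cl2) should give (R)-2,3-dioxononadecan-6-yl acetate F1.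
- A crossed Claisen condensation with dimethyl oxalate (LiHMDS, THF, −78 → 0 °C) should occur at the unhindered methyl group C6. It should give methyl (R)-8-acetoxy-2,4,5-trioxohenicosanoate F2.
- Under the same base, C3 closes onto the ester carbon C2 by Dieckmann condensation. This should give (R)-1-(2,5-dihydroxy-3,6-dioxocyclohexa-1,4-dien-1-yl)pentadecan-2-yl acetate F3.
- Brief acid-catalysed methanolysis (MeOH, cat. H2SO4) should etherify only the unhindered vinylogous acid at C5, next to C6–H, giving 12.

Step 2. Premature collapse of the tetrahedral intermediate would allow a second addition of the organolithium. The enol ether may also hydrolyse during work-up.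
- The fallback sets out from 4 and returns at 7.
- Aminolysis of the lactone with MeNH(OMe)·HCl and AlMe3 (CH2Cl2) should give (R)-4-hydroxy-N-methoxy-N-methylheptadecanamide F4.
- F4 is treated with two equivalents of 6; the first only deprotonates the alcohol.
- The resulting chelated tetrahedral intermediate cannot collapse before the quench, which should deliver 7.

Step 1. Attack of the organometallic on the lactone carbonyl, or reduction at the tosylate carbon, may compete with displacement.
- The fallback sets out from 2 and returns at 4.
- CuI-catalysed opening of (R)-epichlorohydrin (ClC[C@H]1CO1) by 2 at the epoxide CH2 should give (R)-1-chloropentadecan-2-ol F5.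
- NaOH should close F5 to (R)-2-tridecyloxirane F6 without touching the stereocentre.
- Opening of the epoxide terminus with dilithioacetate (AcOH, 2 LDA, THF), then acidic lactonisation, should give 4.

Further compounds
F1 | step 4 | (R)-2,3-dioxononadecan-6-yl acetate | CCCCCCCCCCCCC[C@H](CCC(=O)C(C)=O)OC(C)=O
F2 | step 4 | methyl (R)-8-acetoxy-2,4,5-trioxohenicosanoate | CCCCCCCCCCCCC[C@H](CCC(=O)C(=O)CC(=O)C(=O)OC)OC(C)=O
F3 | step 4 | (R)-1-(2,5-dihydroxy-3,6-dioxocyclohexa-1,4-dien-1-yl)pentadecan-2-yl acetate | CCCCCCCCCCCCC[C@H](CC1=C(O)C(=O)C=C(O)C1=O)OC(C)=O
F4 | step 2 | (R)-4-hydroxy-N-methoxy-N-methylheptadecanamide | CCCCCCCCCCCCC[C@H](CCC(=O)N(C)OC)O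
F5 | step 1 | (R)-1-chloropentadecan-2-ol | ClC[C@H](O)CCCCCCCCCCCCC
F6 | step 1 | (R)-2-tridecyloxirane | CCCCCCCCCCCCC[C@@H]1CO1
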